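**Retrosynthetic overview**

1. Target 33 ⇐ 31 by removal of one acetate and four benzyl ethers; the flavone C2–C1' biaryl bond of 31 is cut to the flavanone boronic acid 26 and the 2-(methylthio)chromone 30 (base-free Liebeskind–Srogl coupling).
2. Ring C of flavanone 24 is cut at C4–C4a (intramolecular Friedel–Crafts acylation) back to acid 22. The strategy rests on this bond: it joins the C4 carbonyl to ring A, a phloroglucinol-derived 3,5-bis(benzyloxy)phenyl ether whose two carbons ortho to O1 (future C4a and C8) are equivalent.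
3. Acid 22 ⇐ primary alcohol 20 ⇐ Mitsunobu etherification (C2–O1, inversion) of the monosilylated syn-1,3-diol 14 with 3,5-bis(benzyloxy)phenol 18.
4. 14 ⇐ Evans syn-aldol of arylacetyl imide 7 with aldehyde 9 (both stereocentres), then reductive removal of the auxiliary.
5. Ring order: the flavone pyranone ring is built in a side branch (30, from acetophenone 27 and CS2); flavanone ring C closes in step 14; all benzene rings come from the starting materials.

Key step: step 14

**Remarks on the chemistry**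

- The target is the 2,3-trans flavanone, (2S,3R). C2 is fixed in step 11 and its C–O bond is not broken afterwards. C3 is set in step 5 and is also the thermodynamically preferred epimer, so leakage through the enol corrects itself.
- The aryl ether is made at the 1,3-diol oxidation level. A β-hydroxy carbonyl compound with an α-aryl group would be expected to eliminate under Mitsunobu conditions, so the carboxyl group is regenerated by oxidation afterwards.
- The 4'-oxygen is carried as a silyl ether through the aldol and hydride steps and changed to the acetate before the benzylic carbinol is activated, because an aryl acetate would not survive reductive removal of the auxiliary.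
- Assumption: compounds 1, 5, 8, 15 and 27 and all reagents are bought.

**Route**

Step 1
Reactants: 1 2-hydroxyphenylacetic acid
Product: 2 2-(5-bromo-2-hydroxyphenyl)acetic acid
Conditions: NBS (1.0 equiv), MeCN, 0 °C to rt
Reagents that add atoms: N-bromosuccinimide, O=C1CCC(=O)N1Br
Why: Electrophilic aromatic bromination of a phenol, which in acetonitrile should go para to the hydroxyl group (C5), the position that later carries the flavone.

Step 2
Reactants: 2 2-(5-bromo-2-hydroxyphenyl)acetic acid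
Product: 4 2-[2-(benzyloxy)-5-bromophenyl]acetic acid, via benzyl ester 3 (not isolated)
Conditions: BnBr (2.2 equiv), K2CO3, DMF, rt to 60 °C; then NaOH, MeOH/THF/H2O, 50 °C; HCl work-up
Reagents that add atoms: benzyl bromide, BrCc1ccccc1
Why: Williamson O-alkylation of phenoxide and carboxylate followed by saponification of the benzyl ester, to which the aryl benzyl ether is inert.

Step 3
Reactants: 4 2-[2-(benzyloxy)-5-bromophenyl]acetic acid; 5 (R)-4-benzyl-1,3-oxazolidin-2-one
Product: 7 (R)-4-benzyl-3-{[2-(benzyloxy)-5-bromophenyl]acetyl}-1,3-oxazolidin-2-one, via mixed pivalic anhydride 6 (not isolated)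
Conditions: PivCl, Et3N, THF, −20 °C; then 5, LiCl, −20 °C to rt
Reagents that add atoms: none
Why: N-acylation of the oxazolidinone by a mixed anhydride, which is attacked at the unhindered arylacetyl carbonyl and not at the pivaloyl carbonyl.

Step 4
Reactants: 8 4-hydroxybenzaldehyde
Product: 9 4-[(tert-butyldimethylsilyl)oxy]benzaldehyde
Conditions: TBSCl, imidazole, DMF, rt
Reagents that add atoms: tert-butyldimethylsilyl chloride, CC(C)(C)[Si](C)(C)Cl
Why: Standard silylation of a phenol, giving a protecting group that tolerates the boron aldol and the hydride reduction that follow.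

Step 5
Reactants: 7 (R)-4-benzyl-3-{[2-(benzyloxy)-5-bromophenyl]acetyl}-1,3-oxazolidin-2-one; 9 4-[(tert-butyldimethylsilyl)oxy]benzaldehyde
Product: 10 (R)-4-benzyl-3-[(2R,3R)-2-[2-(benzyloxy)-5-bromophenyl]-3-{4-[(tert-butyldimethylsilyl)oxy]phenyl}-3-hydroxypropanoyl]-1,3-oxazolidin-2-one
Conditions: Bu2BOTf, i-Pr2NEt, CH2Cl2, −78 to 0 °C; then 9, −78 to 0 °C; pH 7 buffer, MeOH, H2O2, 0 °C
Reagents that add atoms: none
Why: Evans syn-aldol reaction, in which the (Z)-boron enolate reacts through a chair Zimmerman–Traxler transition state on the face away from the benzyl group of the (R)-auxiliary and so should set both stereocentres as (2R,3R).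

Step 6
Reactants: 10 (R)-4-benzyl-3-[(2R,3R)-2-[2-(benzyloxy)-5-bromophenyl]-3-{4-[(tert-butyldimethylsilyl)oxy]phenyl}-3-hydroxypropanoyl]-1,3-oxazolidin-2-one
Product: 11 (1R,2S)-2-[2-(benzyloxy)-5-bromophenyl]-1-{4-[(tert-butyldimethylsilyl)oxy]phenyl}propane-1,3-diol
Conditions: LiBH4, MeOH (2 equiv), THF, 0 °C
Reagents that add atoms: none
Why: Reductive cleavage of the exocyclic imide carbonyl by lithium borohydride, which leaves the aryl silyl ether, the aryl bromide and both stereocentres untouched (the C2 descriptor changes only because the priorities change).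

Step 7
Reactants: 11 (1R,2S)-2-[2-(benzyloxy)-5-bromophenyl]-1-{4-[(tert-butyldimethylsilyl)oxy]phenyl}propane-1,3-diol
Product: 12 (1R,2S)-2-[2-(benzyloxy)-5-bromophenyl]-3-[(tert-butyldimethylsilyl)oxy]-1-{4-[(tert-butyldimethylsilyl)oxy]phenyl}propan-1-ol
Conditions: TBSCl (1.05 equiv), imidazole, CH2Cl2, 0 °C
Reagents that add atoms: tert-butyldimethylsilyl chloride, CC(C)(C)[Si](C)(C)Cl
Why: Selective silylation of the primary hydroxyl group in the presence of the hindered secondary benzylic one.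

Step 8
Reactants: 12 (1R,2S)-2-[2-(benzyloxy)-5-bromophenyl]-3-[(tert-butyldimethylsilyl)oxy]-1-{4-[(tert-butyldimethylsilyl)oxy]phenyl}propan-1-ol
Product: 14 4-[(1R,2S)-2-[2-(benzyloxy)-5-bromophenyl]-3-[(tert-butyldimethylsilyl)oxy]-1-hydroxypropyl]phenyl acetate, via phenol 13 (not isolated)
Conditions: Cs2CO3 (0.5 equiv), DMF/H2O 10:1, rt; aqueous work-up; crude, Ac2O (1.1 equiv), Et3N, CH2Cl2, 0 °C
Reagents that add atoms: acetic anhydride, CC(=O)OC(C)=O
Why: Carbonate in wet DMF cleaves aryl silyl ethers much faster than alkyl ones, and the phenol is then acetylated chemoselectively over the hindered secondary alcohol, which turns the para donor into a non-donor before the benzylic carbinol is activated.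

Step 9
Reactants: 15 phloroglucinol
Product: 16 benzene-1,3,5-triyl triacetate
Conditions: Ac2O, pyridine, rt
Reagents that add atoms: acetic anhydride, CC(=O)OC(C)=O
Why: Exhaustive O-acetylation, which masks the phenol so that the carbon nucleophilicity of free phloroglucinol does not interfere in the benzylation.

Step 10
Reactants: 16 benzene-1,3,5-triyl triacetate
Product: 18 3,5-bis(benzyloxy)phenol, via 3,5-bis(benzyloxy)phenyl acetate 17 (not isolated)
Conditions: BnCl (2.1 equiv), NaH (4.2 equiv), H2O (2.1 equiv, slow addition), DMF, 0 °C to rt; then NaOH, MeOH/H2O, rt; HCl work-up; chromatography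
Reagents that add atoms: benzyl chloride, ClCc1ccccc1
Why: In situ deacetylation–benzylation, in which hydroxide made from NaH and water releases the phenoxides one at a time and each is O-benzylated at once, so that C-benzylation is avoided and the stoichiometry stops the sequence at two benzyl groups before the last acetate is saponified.

Step 11
Reactants: 14 4-[(1R,2S)-2-[2-(benzyloxy)-5-bromophenyl]-3-[(tert-butyldimethylsilyl)oxy]-1-hydroxypropyl]phenyl acetate; 18 3,5-bis(benzyloxy)phenol
Product: 19 4-[(1S,2S)-2-[2-(benzyloxy)-5-bromophenyl]-1-[3,5-bis(benzyloxy)phenoxy]-3-[(tert-butyldimethylsilyl)oxy]propyl]phenyl acetate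
Conditions: PPh3, DIAD, toluene, 0 °C to rt
Reagents that add atoms: none
Why: Mitsunobu etherification, in which the phenoxide displaces the alkoxyphosphonium group by SN2 with inversion and so should set the future C2 as (S), while the para-acetoxy group disfavours ionisation and no carbonyl group is present to open an E1cB path.

Step 12
Reactants: 19 4-[(1S,2S)-2-[2-(benzyloxy)-5-bromophenyl]-1-[3,5-bis(benzyloxy)phenoxy]-3-[(tert-butyldimethylsilyl)oxy]propyl]phenyl acetate
Product: 20 4-[(1S,2S)-2-[2-(benzyloxy)-5-bromophenyl]-1-[3,5-bis(benzyloxy)phenoxy]-3-hydroxypropyl]phenyl acetate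
Conditions: HF·pyridine, pyridine, THF, 0 °C to rt
Reagents that add atoms: none
Why: Fluoride cleavage of the alkyl silyl ether under buffered conditions that the aryl acetate and the aryl ethers should tolerate.

Step 13
Reactants: 20 4-[(1S,2S)-2-[2-(benzyloxy)-5-bromophenyl]-1-[3,5-bis(benzyloxy)phenoxy]-3-hydroxypropyl]phenyl acetate
Product: 22 (2R,3S)-3-[4-(acetyloxy)phenyl]-2-[2-(benzyloxy)-5-bromophenyl]-3-[3,5-bis(benzyloxy)phenoxy]propanoic acid, via aldehyde 21 (not isolated)
Conditions: Dess–Martin periodinane, CH2Cl2, 0 °C to rt; filtration; then NaClO2, NaH2PO4, 2-methyl-2-butene (large excess), t-BuOH/THF/H2O, 0 °C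
Reagents that add atoms: sodium chlorite, [Na+].[O-]Cl=O
Why: Dess–Martin oxidation followed by Pinnick oxidation, both run without base so that the α-aryl aldehyde is not exposed to conditions for epimerisation or β-elimination of the aryloxide, with the alkene scavenger keeping hypochlorous acid away from the electron-rich ring.

Step 14
Reactants: 22 (2R,3S)-3-[4-(acetyloxy)phenyl]-2-[2-(benzyloxy)-5-bromophenyl]-3-[3,5-bis(benzyloxy)phenoxy]propanoic acid
Product: 24 4-[(2S,3R)-5,7-bis(benzyloxy)-3-[2-(benzyloxy)-5-bromophenyl]-4-oxo-3,4-dihydro-2H-chromen-2-yl]phenyl acetate, via mixed trifluoroacetic anhydride 23 (not isolated)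
Conditions: TFAA (2 equiv), CH2Cl2, 0 °C, then rt briefly
Reagents that add atoms: none
Why: TFAA converts the acid into the acyl trifluoroacetate 23, whose carbonyl carbon (free or incipient acylium) is attacked by the ring-A carbon ortho to the ether oxygen and para to a benzyloxy group, and loss of the proton restores the arene with the new C4–C4a bond. The closest known reaction type is the acid-mediated cyclisation of 3-aryloxypropanoic acids to chroman-4-ones (intramolecular Friedel–Crafts acylation). Ring C closes in a 6-exo-trig mode at the acyl carbon, the attacking arene C=C lying inside the new six-membered ring. No stereocentre is created: C2 is carried in from step 11 and its C–O bond is not touched, and C3 keeps its configuration or, if it passes through the enol, returns to the favoured trans (diequatorial) arrangement of the target. The step needs regioselectivity on ring A and chemoselectivity against other nucleophilic sites: the first is removed by the local twofold symmetry of the 3,5-bis(benzyloxy)phenoxy ring (the position between the two benzyloxy groups cannot reach the acyl carbon), and the second follows from the far higher nucleophilicity of the phloroglucinol-type ring compared with the acetoxy-deactivated C2 aryl (which would give an indanone) and with the ortho-benzyloxy oxygen of the C3 aryl. The para-acetoxy group keeps the benzylic C2–O bond from ionising in the trifluoroacetic acid that is released, and low temperature with a short reaction time should spare the benzyl ethers.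

Step 15
Reactants: 24 4-[(2S,3R)-5,7-bis(benzyloxy)-3-[2-(benzyloxy)-5-bromophenyl]-4-oxo-3,4-dihydro-2H-chromen-2-yl]phenyl acetate
Product: 25 4-[(2S,3R)-5,7-bis(benzyloxy)-3-[2-(benzyloxy)-5-(4,4,5,5-tetramethyl-1,3,2-dioxaborolan-2-yl)phenyl]-4-oxo-3,4-dihydro-2H-chromen-2-yl]phenyl acetate
Conditions: B2pin2, Pd(OAc)2/XPhos (cat.), potassium 2-ethylhexanoate, i-PrOAc, 35 °C
Reagents that add atoms: bis(pinacolato)diboron, CC1(C)OB(OC1(C)C)B1OC(C)(C)C(C)(C)O1
Why: Miyaura borylation of the unhindered aryl bromide, run with a lipophilic carboxylate base that allows 35 °C, which limits enolisation at C3 (and with it retro-oxa-Michael opening of ring C) and spares the aryl acetate.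

Step 16
Reactants: 25 4-[(2S,3R)-5,7-bis(benzyloxy)-3-[2-(benzyloxy)-5-(4,4,5,5-tetramethyl-1,3,2-dioxaborolan-2-yl)phenyl]-4-oxo-3,4-dihydro-2H-chromen-2-yl]phenyl acetate
Product: 26 {3-[(2S,3R)-2-[4-(acetyloxy)phenyl]-5,7-bis(benzyloxy)-4-oxo-3,4-dihydro-2H-chromen-3-yl]-4-(benzyloxy)phenyl}boronic acid
Conditions: NaIO4, THF/H2O 4:1, rt; then 1 M HCl, rt
Reagents that add atoms: water, O
Why: Periodate cleaves the pinacol released in the hydrolysis equilibrium and so drives the ester to the free boronic acid that the base-free coupling needs, under conditions (rt, dilute acid) that should not affect the flavanone or the acetate.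

Step 17
Reactants: 27 1-(2,6-dihydroxy-4-methoxyphenyl)ethan-1-one
Product: 28 1-[2-(benzyloxy)-6-hydroxy-4-methoxyphenyl]ethan-1-one
Conditions: BnBr (1.05 equiv), K2CO3, acetone, reflux
Reagents that add atoms: benzyl bromide, BrCc1ccccc1
Why: Williamson mono-O-benzylation, which stops after one alkylation because the remaining hydroxyl group is held in a hydrogen bond to the ketone.

Step 18
Reactants: 28 1-[2-(benzyloxy)-6-hydroxy-4-methoxyphenyl]ethan-1-one
Product: 30 5-(benzyloxy)-7-methoxy-2-(methylsulfanyl)-4H-chromen-4-one, via chromene-2-thione 29 (not isolated)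
Conditions: CS2, t-BuOK (3 equiv), THF, 0 °C to rt; 10% H2SO4 work-up; crude, MeI (1.1 equiv), K2CO3, acetone, rt
Reagents that add atoms: carbon disulfide, S=C=S; iodomethane, CI
Why: The ketone enolate adds to carbon disulfide and the phenol closes onto the dithioacid with loss of hydrogen sulfide on acidification (the 4-hydroxydithiocoumarin synthesis), after which the soft sulfur is methylated to give the chromone thioether.

Step 19
Reactants: 26 {3-[(2S,3R)-2-[4-(acetyloxy)phenyl]-5,7-bis(benzyloxy)-4-oxo-3,4-dihydro-2H-chromen-3-yl]-4-(benzyloxy)phenyl}boronic acid; 30 5-(benzyloxy)-7-methoxy-2-(methylsulfanyl)-4H-chromen-4-one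
Product: 31 4-[(2S,3R)-5,7-bis(benzyloxy)-3-{2-(benzyloxy)-5-[5-(benzyloxy)-7-methoxy-4-oxo-4H-chromen-2-yl]phenyl}-4-oxo-3,4-dihydro-2H-chromen-2-yl]phenyl acetate
Conditions: Pd2(dba)3 (cat.), tri(2-furyl)phosphine, CuTC (2 equiv), THF, 50 °C, argon
Reagents that add atoms: none
Why: Liebeskind–Srogl coupling, in which Pd(0) inserts into the C2–S bond of the vinylogous thiol ester and the copper(I) carboxylate takes up the thiolate and activates the boronic acid for transmetalation without added base, so that the flavanone stereocentres and the acetate are not exposed to base.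

Step 20
Reactants: 31 4-[(2S,3R)-5,7-bis(benzyloxy)-3-{2-(benzyloxy)-5-[5-(benzyloxy)-7-methoxy-4-oxo-4H-chromen-2-yl]phenyl}-4-oxo-3,4-dihydro-2H-chromen-2-yl]phenyl acetate
Product: 32 (2S,3R)-5,7-bis(benzyloxy)-3-{2-(benzyloxy)-5-[5-(benzyloxy)-7-methoxy-4-oxo-4H-chromen-2-yl]phenyl}-2-(4-hydroxyphenyl)-2,3-dihydro-4H-chromen-4-one
Conditions: HCl (1.25 M in MeOH), THF, rt
Reagents that add atoms: none
Why: Acid-catalysed transesterification of the aryl acetate with methanol, chosen because base would open the flavanone to the chalcone and racemise C2.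

Step 21
Reactants: 32 (2S,3R)-5,7-bis(benzyloxy)-3-{2-(benzyloxy)-5-[5-(benzyloxy)-7-methoxy-4-oxo-4H-chromen-2-yl]phenyl}-2-(4-hydroxyphenyl)-2,3-dihydro-4H-chromen-4-one
Product: 33 (2S,3R)-5,7-dihydroxy-3-[2-hydroxy-5-(5-hydroxy-7-methoxy-4-oxo-4H-chromen-2-yl)phenyl]-2-(4-hydroxyphenyl)-2,3-dihydro-4H-chromen-4-one
Conditions: H2 (1 atm), 10% Pd/C, EtOAc/MeOH, rt
Reagents that add atoms: none
Why: Catalytic hydrogenolysis of the four benzyl ethers under neutral conditions, under which the flavone C2=C3 bond and the flavanone C2–O1 bond are expected to be reduced much more slowly.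

**Compound list**

1 | 2-hydroxyphenylacetic acid | OC(=O)Cc1ccccc1O | starting material
2 | 2-(5-bromo-2-hydroxyphenyl)acetic acid | OC(=O)Cc1cc(Br)ccc1O | intermediate
3 | benzyl 2-[2-(benzyloxy)-5-bromophenyl]acetate | O=C(Cc1cc(Br)ccc1OCc1ccccc1)OCc1ccccc1 | intermediate
4 | 2-[2-(benzyloxy)-5-bromophenyl]acetic acid | OC(=O)Cc1cc(Br)ccc1OCc1ccccc1 | intermediate
5 | (R)-4-benzyl-1,3-oxazolidin-2-one | O=C1N[C@H](Cc2ccccc2)CO1 | starting material
6 | 2-[2-(benzyloxy)-5-bromophenyl]acetic pivalic anhydride | CC(C)(C)C(=O)OC(=O)Cc1cc(Br)ccc1OCc1ccccc1 | intermediate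
7 | (R)-4-benzyl-3-{[2-(benzyloxy)-5-bromophenyl]acetyl}-1,3-oxazolidin-2-one | O=C(Cc1cc(Br)ccc1OCc1ccccc1)N1[C@H](Cc2ccccc2)COC1=O | intermediate
8 | 4-hydroxybenzaldehyde | O=Cc1ccc(O)cc1 | starting material
9 | 4-[(tert-butyldimethylsilyl)oxy]benzaldehyde | O=Cc1ccc(O[Si](C)(C)C(C)(C)C)cc1 | intermediate
10 | (R)-4-benzyl-3-[(2R,3R)-2-[2-(benzyloxy)-5-bromophenyl]-3-{4-[(tert-butyldimethylsilyl)oxy]phenyl}-3-hydroxypropanoyl]-1,3-oxazolidin-2-one | Brc1ccc(OCc2ccccc2)c([C@H]([C@@H](O)c2ccc(O[Si](C)(C)C(C)(C)C)cc2)C(=O)N2[C@H](Cc3ccccc3)COC2=O)c1 | intermediate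
11 | (1R,2S)-2-[2-(benzyloxy)-5-bromophenyl]-1-{4-[(tert-butyldimethylsilyl)oxy]phenyl}propane-1,3-diol | Brc1ccc(OCc2ccccc2)c([C@H]([C@@H](O)c2ccc(O[Si](C)(C)C(C)(C)C)cc2)CO)c1 | intermediate
12 | (1R,2S)-2-[2-(benzyloxy)-5-bromophenyl]-3-[(tert-butyldimethylsilyl)oxy]-1-{4-[(tert-butyldimethylsilyl)oxy]phenyl}propan-1-ol | Brc1ccc(OCc2ccccc2)c([C@H]([C@@H](O)c2ccc(O[Si](C)(C)C(C)(C)C)cc2)CO[Si](C)(C)C(C)(C)C)c1 | intermediate
13 | 4-[(1R,2S)-2-[2-(benzyloxy)-5-bromophenyl]-3-[(tert-butyldimethylsilyl)oxy]-1-hydroxypropyl]phenol | Brc1ccc(OCc2ccccc2)c([C@H]([C@@H](O)c2ccc(O)cc2)CO[Si](C)(C)C(C)(C)C)c1 | intermediate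
14 | 4-[(1R,2S)-2-[2-(benzyloxy)-5-bromophenyl]-3-[(tert-butyldimethylsilyl)oxy]-1-hydroxypropyl]phenyl acetate | Brc1ccc(OCc2ccccc2)c([C@H]([C@@H](O)c2ccc(OC(C)=O)cc2)CO[Si](C)(C)C(C)(C)C)c1 | intermediate
15 | phloroglucinol (benzene-1,3,5-triol) | Oc1cc(O)cc(O)c1 | starting material
16 | benzene-1,3,5-triyl triacetate | CC(=O)Oc1cc(OC(C)=O)cc(OC(C)=O)c1 | intermediate
17 | 3,5-bis(benzyloxy)phenyl acetate | CC(=O)Oc1cc(OCc2ccccc2)cc(OCc2ccccc2)c1 | intermediate
18 | 3,5-bis(benzyloxy)phenol | Oc1cc(OCc2ccccc2)cc(OCc2ccccc2)c1 | intermediate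
19 | 4-[(1S,2S)-2-[2-(benzyloxy)-5-bromophenyl]-1-[3,5-bis(benzyloxy)phenoxy]-3-[(tert-butyldimethylsilyl)oxy]propyl]phenyl acetate | Brc1ccc(OCc2ccccc2)c([C@H]([C@H](Oc2cc(OCc3ccccc3)cc(OCc3ccccc3)c2)c2ccc(OC(C)=O)cc2)CO[Si](C)(C)C(C)(C)C)c1 | intermediate
20 | 4-[(1S,2S)-2-[2-(benzyloxy)-5-bromophenyl]-1-[3,5-bis(benzyloxy)phenoxy]-3-hydroxypropyl]phenyl acetate | Brc1ccc(OCc2ccccc2)c([C@H]([C@H](Oc2cc(OCc3ccccc3)cc(OCc3ccccc3)c2)c2ccc(OC(C)=O)cc2)CO)c1 | intermediate
21 | 4-[(1S,2R)-2-[2-(benzyloxy)-5-bromophenyl]-1-[3,5-bis(benzyloxy)phenoxy]-3-oxopropyl]phenyl acetate | Brc1ccc(OCc2ccccc2)c([C@H]([C@H](Oc2cc(OCc3ccccc3)cc(OCc3ccccc3)c2)c2ccc(OC(C)=O)cc2)C=O)c1 | intermediate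
22 | (2R,3S)-3-[4-(acetyloxy)phenyl]-2-[2-(benzyloxy)-5-bromophenyl]-3-[3,5-bis(benzyloxy)phenoxy]propanoic acid | Brc1ccc(OCc2ccccc2)c([C@H]([C@H](Oc2cc(OCc3ccccc3)cc(OCc3ccccc3)c2)c2ccc(OC(C)=O)cc2)C(=O)O)c1 | intermediate
23 | (2R,3S)-3-[4-(acetyloxy)phenyl]-2-[2-(benzyloxy)-5-bromophenyl]-3-[3,5-bis(benzyloxy)phenoxy]propanoic trifluoroacetic anhydride | Brc1ccc(OCc2ccccc2)c([C@H]([C@H](Oc2cc(OCc3ccccc3)cc(OCc3ccccc3)c2)c2ccc(OC(C)=O)cc2)C(=O)OC(=O)C(F)(F)F)c1 | intermediate
24 | 4-[(2S,3R)-5,7-bis(benzyloxy)-3-[2-(benzyloxy)-5-bromophenyl]-4-oxo-3,4-dihydro-2H-chromen-2-yl]phenyl acetate | Brc1ccc(OCc2ccccc2)c([C@H]2C(=O)c3c(OCc4ccccc4)cc(OCc4ccccc4)cc3O[C@@H]2c2ccc(OC(C)=O)cc2)c1 | intermediate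
25 | 4-[(2S,3R)-5,7-bis(benzyloxy)-3-[2-(benzyloxy)-5-(4,4,5,5-tetramethyl-1,3,2-dioxaborolan-2-yl)phenyl]-4-oxo-3,4-dihydro-2H-chromen-2-yl]phenyl acetate | CC1(C)OB(OC1(C)C)c1ccc(OCc2ccccc2)c([C@H]2C(=O)c3c(OCc4ccccc4)cc(OCc4ccccc4)cc3O[C@@H]2c2ccc(OC(C)=O)cc2)c1 | intermediate
26 | {3-[(2S,3R)-2-[4-(acetyloxy)phenyl]-5,7-bis(benzyloxy)-4-oxo-3,4-dihydro-2H-chromen-3-yl]-4-(benzyloxy)phenyl}boronic acid | OB(O)c1ccc(OCc2ccccc2)c([C@H]2C(=O)c3c(OCc4ccccc4)cc(OCc4ccccc4)cc3O[C@@H]2c2ccc(OC(C)=O)cc2)c1 | intermediate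
27 | 1-(2,6-dihydroxy-4-methoxyphenyl)ethan-1-one | CC(=O)c1c(O)cc(OC)cc1O | starting material
28 | 1-[2-(benzyloxy)-6-hydroxy-4-methoxyphenyl]ethan-1-one | CC(=O)c1c(O)cc(OC)cc1OCc1ccccc1 | intermediate
29 | 5-(benzyloxy)-4-hydroxy-7-methoxy-2H-chromene-2-thione | COc1cc(OCc2ccccc2)c2c(O)cc(=S)oc2c1 | intermediate
30 | 5-(benzyloxy)-7-methoxy-2-(methylsulfanyl)-4H-chromen-4-one | COc1cc(OCc2ccccc2)c2c(=O)cc(SC)oc2c1 | intermediate
31 | 4-[(2S,3R)-5,7-bis(benzyloxy)-3-{2-(benzyloxy)-5-[5-(benzyloxy)-7-methoxy-4-oxo-4H-chromen-2-yl]phenyl}-4-oxo-3,4-dihydro-2H-chromen-2-yl]phenyl acetate | COc1cc(OCc2ccccc2)c2c(=O)cc(-c3ccc(OCc4ccccc4)c([C@H]4C(=O)c5c(OCc6ccccc6)cc(OCc6ccccc6)cc5O[C@@H]4c4ccc(OC(C)=O)cc4)c3)oc2c1 | intermediate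
32 | (2S,3R)-5,7-bis(benzyloxy)-3-{2-(benzyloxy)-5-[5-(benzyloxy)-7-methoxy-4-oxo-4H-chromen-2-yl]phenyl}-2-(4-hydroxyphenyl)-2,3-dihydro-4H-chromen-4-one | COc1cc(OCc2ccccc2)c2c(=O)cc(-c3ccc(OCc4ccccc4)c([C@H]4C(=O)c5c(OCc6ccccc6)cc(OCc6ccccc6)cc5O[C@@H]4c4ccc(O)cc4)c3)oc2c1 | intermediate
33 | (2S,3R)-5,7-dihydroxy-3-[2-hydroxy-5-(5-hydroxy-7-methoxy-4-oxo-4H-chromen-2-yl)phenyl]-2-(4-hydroxyphenyl)-2,3-dihydro-4H-chromen-4-one | COc1cc(O)c2c(=O)cc(-c3ccc(O)c([C@H]4C(=O)c5c(O)cc(O)cc5O[C@@H]4c4ccc(O)cc4)c3)oc2c1 | target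

**Step count**

Total: 21 steps. Longest linear sequence: 16 steps (1 to 33 through steps 1, 2, 3, 5, 6, 7, 8, 11, 12, 13, 14, 15, 16, 19, 20 and 21).

**Steps most likely to fail**

Step 14 (key step). The acyl trifluoroacetate may be diverted before the arene attacks it: capture by the ortho-benzyloxy oxygen of the neighbouring aryl with loss of benzyl (lactonisation), acid-induced loss of benzyl groups, or ionisation and β-elimination at the benzylic aryl ether. The fallback sets out from 4, 18 and 8 and comes back at 24; it reverses the order of bond formation in ring C, C4–C4a first and C2–O1 last. Acid 4 would be converted with oxalyl chloride and catalytic DMF into 2-[2-(benzyloxy)-5-bromophenyl]acetyl chloride F1, which should C-acylate the bromomagnesium phenoxide of 18 (from EtMgBr, toluene) ortho to oxygen to give the deoxybenzoin 2-[2-(benzyloxy)-5-bromophenyl]-1-[2,4-bis(benzyloxy)-6-hydroxyphenyl]ethan-1-one F2. Condensation of F2 with aldehyde 8 (piperidine, EtOH, reflux; aldol condensation followed by oxa-Michael closure) should give racemic trans-5,7-bis(benzyloxy)-3-[2-(benzyloxy)-5-bromophenyl]-2-(4-hydroxyphenyl)chroman-4-one F3. Acetylation (Ac2O, pyridine) would give the racemic trans acetate F4, from which the (2S,3R) enantiomer 24 is separated by preparative HPLC on a chiral stationary phase. This path gives up the auxiliary control and pays for it with a resolution.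

Step 11. The activated benzylic alcohol may eliminate to the stilbene, or substitution at the hindered carbinol may be so slow that acetyl transfer to the phenol and reduction of the azo reagent take over. The fallback sets out from 14 and comes back at 19; it replaces the azodicarboxylate system by an oxidation–reduction condensation through a pre-formed P(III) ester, so that no hydrazide base is present. Alcohol 14 would be converted with Ph2PCl, Et3N and catalytic DMAP in THF into 4-[(1R,2S)-2-[2-(benzyloxy)-5-bromophenyl]-3-[(tert-butyldimethylsilyl)oxy]-1-[(diphenylphosphanyl)oxy]propyl]phenyl acetate F5. Treatment of F5 with phenol 18 and 2,6-dimethyl-1,4-benzoquinone in CH2Cl2 at rt (Mukaiyama oxidation–reduction condensation) should give 19 with inversion.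

Step 15. The carboxylate base may enolise C3 of the flavanone and open ring C by retro-oxa-Michael reaction, which would erode the configuration at C2; the boron compounds may also protodeboronate in steps 16 and 19. The fallback sets out from 24 and comes back at 31; it uses neutral tin chemistry and skips 25 and 26. Bromide 24 would be heated with hexamethylditin and Pd(PPh3)4 in toluene at 100 °C to give 4-[(2S,3R)-5,7-bis(benzyloxy)-3-[2-(benzyloxy)-5-(trimethylstannyl)phenyl]-4-oxo-3,4-dihydro-2H-chromen-2-yl]phenyl acetate F6. Coupling of F6 with thioether 30 (Pd(PPh3)4, copper(I) diphenylphosphinate, THF, 50 °C; the thioether–stannane variant of the Liebeskind–Srogl coupling) should give 31 without any base.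

**Further compounds**

F1 | step 14 | 2-[2-(benzyloxy)-5-bromophenyl]acetyl chloride | O=C(Cl)Cc1cc(Br)ccc1OCc1ccccc1
F2 | step 14 | 2-[2-(benzyloxy)-5-bromophenyl]-1-[2,4-bis(benzyloxy)-6-hydroxyphenyl]ethan-1-one | O=C(Cc1cc(Br)ccc1OCc1ccccc1)c1c(O)cc(OCc2ccccc2)cc1OCc1ccccc1
F3 | step 14 | racemic trans-5,7-bis(benzyloxy)-3-[2-(benzyloxy)-5-bromophenyl]-2-(4-hydroxyphenyl)chroman-4-one | Oc1ccc(cc1)C1Oc2cc(OCc3ccccc3)cc(OCc3ccccc3)c2C(=O)C1c1cc(Br)ccc1OCc1ccccc1
F4 | step 14 | racemic trans-4-[5,7-bis(benzyloxy)-3-[2-(benzyloxy)-5-bromophenyl]-4-oxochroman-2-yl]phenyl acetate | CC(=O)Oc1ccc(cc1)C1Oc2cc(OCc3ccccc3)cc(OCc3ccccc3)c2C(=O)C1c1cc(Br)ccc1OCc1ccccc1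
F5 | step 11 | 4-[(1R,2S)-2-[2-(benzyloxy)-5-bromophenyl]-3-[(tert-butyldimethylsilyl)oxy]-1-[(diphenylphosphanyl)oxy]propyl]phenyl acetate | Brc1ccc(OCc2ccccc2)c([C@H]([C@@H](OP(c2ccccc2)c2ccccc2)c2ccc(OC(C)=O)cc2)CO[Si](C)(C)C(C)(C)C)c1
F6 | step 15 | 4-[(2S,3R)-5,7-bis(benzyloxy)-3-[2-(benzyloxy)-5-(trimethylstannyl)phenyl]-4-oxo-3,4-dihydro-2H-chromen-2-yl]phenyl acetate | C[Sn](C)(C)c1ccc(OCc2ccccc2)c([C@H]2C(=O)c3c(OCc4ccccc4)cc(OCc4ccccc4)cc3O[C@@H]2c2ccc(OC(C)=O)cc2)c1
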